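(The data were generated by integration with made-up constants; scatter was added.)

You cannot read grey, ochre, red, violet or blue off the two earlier runs at the same minute, for their G differs from both.

in all of them: L 0.10 M; E 38 µM

| run | G | remark | time |
|---|---|---|---|
| north | 3 µM | run made earlier |  |
| north-east | 42 µM | run made earlier |  |
| grey | 2.5 µM |  | 4.0 min |
| ochre | 5.0 µM |  | 4.0 min |
| red | 10 µM |  | 4.0 min |
| violet | 20 µM |  | 4.0 min |
| blue | 40 µM |  | 4.0 min |

- north (time / min: X / %, L / %): 1.00: 9, 92; 2.00: 14, 80; 3.00: 21, 72; 4.00: 27, 66
- north-east (time / min: X / %, L / %): 1.00: 52, 3; 2.00: 23, 4; 3.00: 12, 0; 4.00: 12, 0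

(readings scatter by 2 percentage points)

- the numbers in the tables scatter by 2 percentage points (one standard deviation)
- steps under discussion: L + G -> X + G; X + G <-> J + G; G + E <-> Z
- "hardly changes" means that all values lie within two and a half points (for a concentration: within two and a half percent of the largest)

1. [X] at the end for grey, ochre, red, violet, blue, in this order
2. the course of these numbers from the first flask to the last (hardly changes / rises, then falls / falls all the way / falls, then rises / rises all the way)

But G is a catalyst. L + G -> X + G and X + G <-> J + G both give it back, and you take both rates to carry it as a factor. So G and time should enter as a product. You assume that E, charged at 38 µM, takes the same share of G in the flasks and in the runs. Then multiply G charged by elapsed time and divide by 42 µM. For violet this reads 1.90 min: the clock, the north-east minutes a flask has lived.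

Climb the ladder on this clock, fastest first. In the north-east run L reads 3% at 1.00 min, a rough life of 0.285 min. Early L is slower: the north run ends at clock 0.286 min and gives a life of 0.688 min. X, the intermediate, relaxes slower than that, with a life of 0.775 min, towards a floor of 12%. Blue's clock, 3.81 min, is longer than that life, so you read blue on the floor. Red, at 0.952 min, reads 52%. Violet reads 23%. Grey falls among the north readings at 23.0%.

Ochre, at 0.476 min, lies in the gap, so iterate. The north life makes X 50.0% if none goes on to J. Put that back, with mean X at 0.5 of its end value, and X becomes 36.5%. Once more gives 40.1%.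

The forecast gives 0.026 M, 0.044 M, 0.059 M, 0.044 M and 0.013 M of the 0.10 M charged, so rises, then falls: “X is an intermediate, so it rises, then falls”. You agree on the shape but part at violet, where its 44.0% is more than your 23%.

    L + G → X + G, rate k1*[L]*[G]/(1 + ([L]/Km1) + ([L]/Ksi1)^2) (0.0926 M, 0.0706 M, k = 2420 M⁻¹ s⁻¹)
    X + G ⇌ J + G, rate k2*[G]*[X] forward; the back reaction follows from the equilibrium constant (K = 6.90, k = 589 M⁻¹ s⁻¹)
    G + E ⇌ Z, settled at all times (K = 8400 M⁻¹)

X ended at 0.0244 M, 0.0432 M, 0.0530 M, 0.0269 M and 0.0137 M of the 0.10 M charged, so rises, then falls. In violet, L + G -> X + G ran while L stood at 7.90% at 2.00 min, and X + G <-> J + G then carried on to X 26.9% and J 73.0% at 4.00 min, with clock 1.90 min. Blue shows the same clock, 1.90 min, at 2.00 min, and there X stood at 26.1%.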